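**Retrosynthetic overview**

1. Numbering: left decalin C1–C10 (C4 = quaternary carbon with CH3 and the CH2CH2 bridge, C5=C6 alkene, C8 = CHCH3, C9 = C(CH3)(CH2Ar), C10 = fusion CH; ring B = C1–C5/C10, ring A = C5–C10); right decalin primed (ring C = C5'–C10' with C8'/C9', ring D = C1'–C5'/C10' with C4'Me2 and the C1'=C10' alkene). Last disconnections: O-sulfation of the hydroquinone, then the C4 and C9 methyl groups, which are carried as the two ends of a temporary lactone C4–CH2–O–C(=O)–C9.
2. Ring A is disconnected by a type 2 intramolecular Diels–Alder reaction between a ring-B 1-vinylcyclohexene (C5=C10, C6=C7) and an (E)-2-(2,5-dimethoxybenzyl)but-2-enoate esterified to the C4–CH2OH arm; the tether sets C8, C9 and C10 from C4 and brings in the arene.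
3. Ring B with the C4 stereocentre is disconnected to cyclopentanone (forward: one-carbon ring expansion). The enabling feature is that C4 lies between C3H2 and the sp2 fusion carbon C5: with C5 as C=O and the C4 methyl at the ester level, ring B is a 2-oxocyclohexane-1-carboxylate, i.e. the product of inserting an α-diazo ester carbon (C4, already carrying the CH2CH2–right-decalin chain) into a C(=O)–CH2 bond of cyclopentanone.
4. Right decalin: ring D by McMurry closure of C1'=C10'; its gem-dimethyl carbon C4' is attached to C5' by tert-alkylation of a ring-C silyl enol ether; C8'/C9' come from asymmetric conjugate methylation/alkylation of 2-methylcyclohex-2-en-1-one.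
5. Order of ring formation: ring C (starting material), ring D, ring B (enlargement of the cyclopentanone ring), ring A (together with the temporary lactone).

Key step: step 11

Remark (assumption): the target is drawn as the free bis(hydrogen sulfate); it is assumed that the bis-sulfate from the last step is brought to this form by cation exchange (it would be stored as a salt).
Abbreviation in names: Dec = (1R,2S,4aR)-1,2,5,5-tetramethyl-1,2,3,4,4a,5,6,7-octahydronaphthalen-1-yl (the right-hand decalin, attached through C9').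
Faces of the left decalin: β = the face that carries the C9 methyl group in the target.

**Route**

Step 1
Reactants: 1 2-methylhex-5-en-2-ol
Product: 2 2-chloro-2-methylhex-5-ene
Conditions: conc. aq. HCl, 0 → 25 °C
Reagents that add atoms: hydrogen chloride, Cl
Why: SN1 substitution of the tertiary alcohol by chloride should be clean because the tertiary cation forms readily while the monosubstituted alkene is not protonated under these conditions; no stereocentre is involved.

Step 2
Reactants: 3 2-methylcyclohex-2-en-1-one; 4 ethyl bromoacetate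
Product: 6 ethyl 2-[(1R,6S)-1,6-dimethyl-2-oxocyclohexyl]acetate, via bromomagnesium enolate 5 (not isolated)
Conditions: MeMgBr, Cu(OTf)2 (3 mol %), chiral imidazolinium chloride (NHC precursor, 4 mol %), Et2O, 0 °C; then 4, DMPU, 0 → 25 °C
Reagents that add atoms: methylmagnesium bromide, C[Mg]Br
Why: Copper-catalysed asymmetric conjugate addition of the Grignard reagent should set C8' (S, catalyst control, catalyst enantiomer chosen accordingly), and the magnesium enolate should then be C-alkylated by the α-bromo ester anti to the new neighbouring methyl group (trans alkylation of a 3-substituted cyclohexanone enolate), which sets the quaternary C9' (R) with the two methyl groups cis.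

Step 3
Reactants: 6 ethyl 2-[(1R,6S)-1,6-dimethyl-2-oxocyclohexyl]acetate
Product: 7 ethyl 2-[(1R,6S)-1,6-dimethyl-2-(trimethylsilyloxy)cyclohex-2-en-1-yl]acetate
Conditions: Me3SiOTf, Et3N, CH2Cl2, 0 °C
Reagents that add atoms: trimethylsilyl trifluoromethanesulfonate, C[Si](C)(C)OS(=O)(=O)C(F)(F)F
Why: Silyl enol ether formation by soft enolization should give one regioisomer, because the ketone can enolize only toward C5' (C9' is quaternary) and the ester is silylated much more slowly.

Step 4
Reactants: 7 ethyl 2-[(1R,6S)-1,6-dimethyl-2-(trimethylsilyloxy)cyclohex-2-en-1-yl]acetate; 2 2-chloro-2-methylhex-5-ene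
Product: 8 ethyl 2-[(1R,3R,6S)-1,6-dimethyl-3-(2-methylhex-5-en-2-yl)-2-oxocyclohexyl]acetate
Conditions: TiCl4, CH2Cl2, −40 °C; then NaOEt, EtOH, 25 °C
Reagents that add atoms: none
Why: Lewis-acid-mediated α-tert-alkylation of the silyl enol ether by the tertiary chloride (SN1-type Mukaiyama alkylation) should form the congested C5'–C4' bond, and base then equilibrates the enolizable C5' to the isomer with the tert-alkyl group equatorial and cis to the C9' acetate arm (C9' methyl axial, all other substituents equatorial), which is the required (R) configuration.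

Step 5
Reactants: 8 ethyl 2-[(1R,3R,6S)-1,6-dimethyl-3-(2-methylhex-5-en-2-yl)-2-oxocyclohexyl]acetate
Product: 9 ethyl 2-[(1R,3R,6S)-1,6-dimethyl-3-(2-methyl-5-oxopentan-2-yl)-2-oxocyclohexyl]acetate
Conditions: O3, CH2Cl2/MeOH, −78 °C; then Me2S
Reagents that add atoms: ozone, [O-][O+]=O
Why: Ozonolysis with reductive work-up should cleave the only C=C bond to the aldehyde (C1') and leave ketone, ester and all stereocentres untouched.

Step 6
Reactants: 9 ethyl 2-[(1R,3R,6S)-1,6-dimethyl-3-(2-methyl-5-oxopentan-2-yl)-2-oxocyclohexyl]acetate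
Product: 10 ethyl 2-Dec-acetate
Conditions: TiCl3(DME)1.5, Zn(Cu), DME, reflux, slow addition
Reagents that add atoms: none
Why: Intramolecular McMurry coupling (low-valent titanium pinacol coupling followed by deoxygenation) should join the ketone carbon C10' and the aldehyde carbon C1' in a six-membered ring closure, which forms ring D and fixes the trisubstituted C1'=C10' alkene regiospecifically, while the ester reacts far more slowly than the aldehyde and C5' already holds its thermodynamic configuration.

Step 7
Reactants: 10 ethyl 2-Dec-acetate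
Product: 11 2-Dec-ethan-1-ol
Conditions: LiAlH4, THF, 0 °C
Reagents that add atoms: none
Why: Hydride reduction of the ester to the primary alcohol should be straightforward, the isolated trisubstituted alkene being inert to LiAlH4.

Step 8
Reactants: 11 2-Dec-ethan-1-ol
Product: 12 2-Dec-ethyl iodide
Conditions: I2, PPh3, imidazole, CH2Cl2, 0 → 25 °C
Reagents that add atoms: iodine, [I][I]
Why: Appel-type iodination should convert the unhindered primary alcohol into the iodide by SN2 displacement of the oxyphosphonium group (the carbinol carbon is two bonds away from the quaternary C9').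

Step 9
Reactants: 12 2-Dec-ethyl iodide; 13 ethyl 3-oxobutanoate
Product: 14 ethyl 2-acetyl-4-Dec-butanoate (both C2 epimers)
Conditions: NaH, THF/DMF, 0 → 60 °C
Reagents that add atoms: none
Why: Acetoacetic ester alkylation: the sodium enolate of 13 should be C-alkylated by the primary iodide (SN2), and the new α-centre need not be controlled because it becomes the diazo carbon.

Step 10
Reactants: 14 ethyl 2-acetyl-4-Dec-butanoate
Product: 15 ethyl 2-diazo-4-Dec-butanoate
Conditions: 4-acetamidobenzenesulfonyl azide, DBU, MeCN, 0 → 25 °C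
Reagents that add atoms: 4-acetamidobenzenesulfonyl azide, CC(=O)Nc1ccc(cc1)S(=O)(=O)N=[N+]=[N-]
Why: Deacylative Regitz diazo transfer: the sulfonyl azide should deliver N2 to the α-carbon while the acetyl group is lost to the sulfonamide nitrogen, giving the α-alkyl-α-diazo ester.

Step 11
Reactants: 15 ethyl 2-diazo-4-Dec-butanoate; 16 cyclopentanone
Product: 18 ethyl (1R)-1-(2-Dec-ethyl)-2-oxocyclohexane-1-carboxylate, via diazonium alkoxide 17 (not isolated)
Conditions: Sc(OTf)3 (10 mol %), chiral N,N'-dioxide ligand (L-pipecolic acid-derived, 11 mol %), 16 (3 equiv), CH2Cl2, −20 °C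
Reagents that add atoms: none
Why: The chiral Sc(OTf)3–N,N'-dioxide complex should activate 16, the nucleophilic diazo carbon of 15 adds to the C=O group to give the diazonium alkoxide 17, and a ring C–C bond then migrates from the carbinol carbon to the diazonium carbon anti to the departing N2 (1,2-shift), which regenerates the carbonyl group. The closest known reaction type is the Lewis-acid-catalysed Tiffeneau–Demjanov-type homologation of cycloalkanones with α-alkyl-α-diazo esters in its catalytic enantioselective form. No ring is closed by cyclization: ring B arises by enlargement of the five-membered ring, the former diazo carbon being inserted as C4 between C5 (C=O) and C3, so that C5, C10, C1, C2 and C3 are the five carbons of 16. The new quaternary stereocentre C4 is set by the catalyst, which differentiates the ester and alkyl flanks of the diazo carbon in the addition step (the ligand enantiomer is chosen for the (R) product), the decalin stereocentres lying three bonds away on a flexible chain and having no influence. The step needs migration to win over epoxide closure and over 1,2-hydride shift of the diazo ester, which the oxophilic Lewis acid at low temperature should secure, and it needs single insertion, which follows because the product ketone is α-quaternary; regioselectivity is no issue because both α-carbons of 16 are equivalent.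

Step 12
Reactants: 18 ethyl (1R)-1-(2-Dec-ethyl)-2-oxocyclohexane-1-carboxylate
Product: 19 ethyl (1R)-1-(2-Dec-ethyl)-2-(trifluoromethylsulfonyloxy)cyclohex-2-ene-1-carboxylate
Conditions: KN(SiMe3)2, THF, −78 °C; then PhNTf2, −78 → 0 °C
Reagents that add atoms: N-phenylbis(trifluoromethanesulfonimide), O=S(=O)(N(c1ccccc1)S(=O)(=O)C(F)(F)F)C(F)(F)F
Why: Enolate O-triflation: deprotonation is possible only at C10 because C4 is quaternary, so the C5=C10 enol triflate should form regiospecifically without touching C4.

Step 13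
Reactants: 19 ethyl (1R)-1-(2-Dec-ethyl)-2-(trifluoromethylsulfonyloxy)cyclohex-2-ene-1-carboxylate
Product: 20 ethyl (1R)-1-(2-Dec-ethyl)-2-ethenylcyclohex-2-ene-1-carboxylate
Conditions: tributyl(vinyl)stannane, Pd(PPh3)4 (5 mol %), LiCl, THF, 65 °C
Reagents that add atoms: tributyl(vinyl)stannane, C=C[Sn](CCCC)(CCCC)CCCC
Why: Stille cross-coupling of the enol triflate (LiCl assists transmetalation) should install the vinyl group and complete the 1-vinylcyclohexene diene (C6=C7, C5=C10).

Step 14
Reactants: 20 ethyl (1R)-1-(2-Dec-ethyl)-2-ethenylcyclohex-2-ene-1-carboxylate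
Product: 21 [(1R)-1-(2-Dec-ethyl)-2-ethenylcyclohex-2-en-1-yl]methanol
Conditions: LiAlH4, Et2O, 0 → 35 °C
Reagents that add atoms: none
Why: Hydride reduction of the neopentyl ester should give the primary alcohol that serves as the tether anchor, the diene being inert to LiAlH4.

Step 15
Reactants: 22 2-(chloromethyl)-1,4-dimethoxybenzene; 23 triethyl phosphonoacetate
Product: 24 ethyl 2-(diethoxyphosphoryl)-3-(2,5-dimethoxyphenyl)propanoate
Conditions: NaH, DME, 0 → 60 °C
Reagents that add atoms: none
Why: SN2 alkylation of the phosphonoacetate sodium enolate with the benzylic chloride should give the monoalkylated phosphonate.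

Step 16
Reactants: 24 ethyl 2-(diethoxyphosphoryl)-3-(2,5-dimethoxyphenyl)propanoate; 25 acetaldehyde
Product: 26 ethyl (2E)-2-[(2,5-dimethoxyphenyl)methyl]but-2-enoate
Conditions: NaH, THF, 0 °C; then 25, 0 → 25 °C
Reagents that add atoms: none
Why: Horner–Wadsworth–Emmons olefination of acetaldehyde should give mainly the (E)-enoate (ester trans to the β-methyl group), the minor (Z) isomer being removed by chromatography.

Step 17
Reactants: 26 ethyl (2E)-2-[(2,5-dimethoxyphenyl)methyl]but-2-enoate
Product: 27 (2E)-2-[(2,5-dimethoxyphenyl)methyl]but-2-enoic acid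
Conditions: LiOH, THF/H2O, 25 °C; then aq. HCl
Reagents that add atoms: lithium hydroxide, [Li+].[OH-]
Why: Saponification of the ethyl ester under mild conditions should not move or isomerize the double bond.

Step 18
Reactants: 21 [(1R)-1-(2-Dec-ethyl)-2-ethenylcyclohex-2-en-1-yl]methanol; 27 (2E)-2-[(2,5-dimethoxyphenyl)methyl]but-2-enoic acid
Product: 28 [(1R)-1-(2-Dec-ethyl)-2-ethenylcyclohex-2-en-1-yl]methyl (2E)-2-[(2,5-dimethoxyphenyl)methyl]but-2-enoate
Conditions: EDC·HCl, DMAP, CH2Cl2, 25 °C
Reagents that add atoms: none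
Why: Steglich esterification (carbodiimide, DMAP) should acylate the neopentyl alcohol without isomerizing the enoate, which places the dienophile on the C4 one-carbon arm.

Step 19
Reactants: 28 [(1R)-1-(2-Dec-ethyl)-2-ethenylcyclohex-2-en-1-yl]methyl (2E)-2-[(2,5-dimethoxyphenyl)methyl]but-2-enoate
Product: 29 bridged lactone: left-half 5(6)-ene octalin with a C4β–CH2–O–C(=O)–C9β lactone bridge, 4α-(2-Dec-ethyl), 8α-CH3, 9α-(2,5-dimethoxybenzyl), 10α-H
Conditions: BHT (cat.), 1,2-dichlorobenzene, 180 °C
Reagents that add atoms: none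
Why: Type 2 intramolecular Diels–Alder reaction ([4+2], tether attached at the internal diene carbon C5 through C4) should close ring A and the temporary seven-membered lactone at once, because the three-atom CH2–O–C(=O) link can reach the dienophile only when it adds to the diene face that carries the C4 arm with its carbonyl endo, which fixes C10–H anti to that arm and the C9 carbonyl syn to it, while the (E) geometry places the C8 methyl cis to the C9 arylmethyl group and the short tether imposes the C9–C10/C7–C8 bond pairing.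

Step 20
Reactants: 29 bridged lactone
Product: 30 diol: 4β,9β-bis(hydroxymethyl) analogue of 33
Conditions: LiAlH4, THF, 0 → 25 °C
Reagents that add atoms: none
Why: Hydride reduction should open the strained lactone to the 1,6-diol, which removes the temporary ring and leaves its two carbons as CH2OH groups on C4 and C9.

Step 21
Reactants: 30 diol
Product: 31 dialdehyde: 4β,9β-diformyl analogue of 33
Conditions: Dess–Martin periodinane, NaHCO3, CH2Cl2, 25 °C
Reagents that add atoms: none
Why: Dess–Martin oxidation of both neopentyl alcohols should give the dialdehyde, which cannot epimerize because both α-carbons are quaternary.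

Step 22
Reactants: 31 dialdehyde
Product: 33 2-{[(1R,2R,5S,8aS)-5-(2-Dec-ethyl)-1,2,5-trimethyl-1,2,3,5,6,7,8,8a-octahydronaphthalen-1-yl]methyl}-1,4-dimethoxybenzene, via bis-hydrazone 32 (not isolated)
Conditions: N2H4·H2O, KOH, diethylene glycol, 130 → 200 °C
Reagents that add atoms: hydrazine (as hydrate), NN (its nitrogen atoms are held only in 32)
Why: Wolff–Kishner reduction under Huang–Minlon conditions should convert both hindered aldehydes through their hydrazones into the C4 and C9 methyl groups, alkenes and aryl methyl ethers being stable to hot KOH.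

Step 23
Reactants: 33 dimethyl ether of the hydroquinone
Product: 34 2-{[(1R,2R,5S,8aS)-5-(2-Dec-ethyl)-1,2,5-trimethyl-1,2,3,5,6,7,8,8a-octahydronaphthalen-1-yl]methyl}benzene-1,4-diol
Conditions: NaSEt, DMF, 140 °C; then aq. HCl, Na2S2O4
Reagents that add atoms: none
Why: SN2 demethylation of both aryl methyl ethers by ethanethiolate should free the hydroquinone without acid, so that the phenol cannot add to the C5=C6 alkene, and dithionite in the work-up prevents oxidation to the quinone.

Step 24
Reactants: 34 hydroquinone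
Product: 35 target
Conditions: SO3·pyridine, pyridine, 40 °C; then cation exchange resin (H+ form), 0 °C
Reagents that add atoms: sulfur trioxide–pyridine complex, O=S(=O)([O-])[n+]1ccccc1
Why: O-Sulfation of both phenols by the SO3·pyridine complex, followed by exchange of pyridinium for H+, should give the bis(hydrogen sulfate) without affecting the two trisubstituted alkenes.

**Compound list**

1 | 2-methylhex-5-en-2-ol | CC(C)(O)CCC=C | starting material
2 | 2-chloro-2-methylhex-5-ene | CC(C)(Cl)CCC=C | intermediate
3 | 2-methylcyclohex-2-en-1-one | CC1=CCCCC1=O | starting material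
4 | ethyl bromoacetate | CCOC(=O)CBr | starting material
5 | bromomagnesium (3S)-2,3-dimethylcyclohex-1-en-1-olate | C[C@H]1CCCC(O[Mg]Br)=C1C | intermediate (not isolated)
6 | ethyl 2-[(1R,6S)-1,6-dimethyl-2-oxocyclohexyl]acetate | CCOC(=O)C[C@@]1(C)C(=O)CCC[C@@H]1C | intermediate
7 | ethyl 2-[(1R,6S)-1,6-dimethyl-2-(trimethylsilyloxy)cyclohex-2-en-1-yl]acetate | CCOC(=O)C[C@@]1(C)C(O[Si](C)(C)C)=CCC[C@@H]1C | intermediate
8 | ethyl 2-[(1R,3R,6S)-1,6-dimethyl-3-(2-methylhex-5-en-2-yl)-2-oxocyclohexyl]acetate | CCOC(=O)C[C@@]1(C)C(=O)[C@H](CC[C@@H]1C)C(C)(C)CCC=C | intermediate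
9 | ethyl 2-[(1R,3R,6S)-1,6-dimethyl-3-(2-methyl-5-oxopentan-2-yl)-2-oxocyclohexyl]acetate | CCOC(=O)C[C@@]1(C)C(=O)[C@H](CC[C@@H]1C)C(C)(C)CCC=O | intermediate
10 | ethyl 2-Dec-acetate | CCOC(=O)C[C@@]1(C)C2=CCCC(C)(C)[C@H]2CC[C@@H]1C | intermediate
11 | 2-Dec-ethan-1-ol | OCC[C@@]1(C)C2=CCCC(C)(C)[C@H]2CC[C@@H]1C | intermediate
12 | 2-Dec-ethyl iodide | ICC[C@@]1(C)C2=CCCC(C)(C)[C@H]2CC[C@@H]1C | intermediate
13 | ethyl 3-oxobutanoate (ethyl acetoacetate) | CCOC(=O)CC(C)=O | starting material
14 | ethyl 2-acetyl-4-Dec-butanoate (C2 epimers) | CCOC(=O)C(CC[C@@]1(C)C2=CCCC(C)(C)[C@H]2CC[C@@H]1C)C(C)=O | intermediate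
15 | ethyl 2-diazo-4-Dec-butanoate | CCOC(=O)C(=[N+]=[N-])CC[C@@]1(C)C2=CCCC(C)(C)[C@H]2CC[C@@H]1C | intermediate
16 | cyclopentanone | O=C1CCCC1 | starting material
17 | diazonium alkoxide betaine (1-oxidocyclopentyl on the diazonium carbon; scandium-bound in the flask) | [O-]C1(CCCC1)[C@@]([N+]#N)(C(=O)OCC)CC[C@@]2(C)C3=CCCC(C)(C)[C@H]3CC[C@@H]2C | intermediate (not isolated)
18 | ethyl (1R)-1-(2-Dec-ethyl)-2-oxocyclohexane-1-carboxylate | O=C1CCCC[C@@]1(C(=O)OCC)CC[C@@]2(C)C3=CCCC(C)(C)[C@H]3CC[C@@H]2C | intermediate
19 | ethyl (1R)-1-(2-Dec-ethyl)-2-(trifluoromethylsulfonyloxy)cyclohex-2-ene-1-carboxylate | O=S(=O)(OC1=CCCC[C@@]1(C(=O)OCC)CC[C@@]2(C)C3=CCCC(C)(C)[C@H]3CC[C@@H]2C)C(F)(F)F | intermediate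
20 | ethyl (1R)-1-(2-Dec-ethyl)-2-ethenylcyclohex-2-ene-1-carboxylate | C=CC1=CCCC[C@@]1(C(=O)OCC)CC[C@@]2(C)C3=CCCC(C)(C)[C@H]3CC[C@@H]2C | intermediate
21 | [(1R)-1-(2-Dec-ethyl)-2-ethenylcyclohex-2-en-1-yl]methanol | C=CC1=CCCC[C@@]1(CO)CC[C@@]2(C)C3=CCCC(C)(C)[C@H]3CC[C@@H]2C | intermediate
22 | 2-(chloromethyl)-1,4-dimethoxybenzene | COc1ccc(OC)c(CCl)c1 | starting material
23 | triethyl phosphonoacetate | CCOC(=O)CP(=O)(OCC)OCC | starting material
24 | ethyl 2-(diethoxyphosphoryl)-3-(2,5-dimethoxyphenyl)propanoate | CCOC(=O)C(Cc1cc(OC)ccc1OC)P(=O)(OCC)OCC | intermediate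
25 | acetaldehyde | CC=O | starting material
26 | ethyl (2E)-2-[(2,5-dimethoxyphenyl)methyl]but-2-enoate | C/C=C(/C(=O)OCC)Cc1cc(OC)ccc1OC | intermediate
27 | (2E)-2-[(2,5-dimethoxyphenyl)methyl]but-2-enoic acid | C/C=C(/C(=O)O)Cc1cc(OC)ccc1OC | intermediate
28 | [(1R)-1-(2-Dec-ethyl)-2-ethenylcyclohex-2-en-1-yl]methyl (2E)-2-[(2,5-dimethoxyphenyl)methyl]but-2-enoate | C=CC1=CCCC[C@@]1(COC(=O)/C(Cc2cc(OC)ccc2OC)=C/C)CC[C@@]3(C)C4=CCCC(C)(C)[C@H]4CC[C@@H]3C | intermediate
29 | bridged lactone (C4β–CH2–O–C(=O)–C9β; 4α-(2-Dec-ethyl), 8α-CH3, 9α-(2,5-dimethoxybenzyl), 10α-H, C5=C6) | C[C@@H]1CC=C2[C@@H](CCC[C@@]2(CO3)CC[C@@]4(C)C5=CCCC(C)(C)[C@H]5CC[C@@H]4C)[C@]1(C3=O)Cc1cc(OC)ccc1OC | intermediate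
30 | diol (4β,9β-bis(hydroxymethyl) analogue of 33) | C[C@@H]1CC=C2[C@@H](CCC[C@@]2(CO)CC[C@@]2(C)C3=CCCC(C)(C)[C@H]3CC[C@@H]2C)[C@]1(CO)Cc1cc(OC)ccc1OC | intermediate
31 | dialdehyde (4β,9β-diformyl analogue of 33) | C[C@@H]1CC=C2[C@@H](CCC[C@@]2(C=O)CC[C@@]2(C)C3=CCCC(C)(C)[C@H]3CC[C@@H]2C)[C@]1(C=O)Cc1cc(OC)ccc1OC | intermediate
32 | bis-hydrazone of 31 | C[C@@H]1CC=C2[C@@H](CCC[C@@]2(C=NN)CC[C@@]2(C)C3=CCCC(C)(C)[C@H]3CC[C@@H]2C)[C@]1(C=NN)Cc1cc(OC)ccc1OC | intermediate (not isolated)
33 | 2-{[(1R,2R,5S,8aS)-5-(2-Dec-ethyl)-1,2,5-trimethyl-1,2,3,5,6,7,8,8a-octahydronaphthalen-1-yl]methyl}-1,4-dimethoxybenzene | C[C@@H]1CC=C2[C@@H](CCC[C@@]2(C)CC[C@@]2(C)C3=CCCC(C)(C)[C@H]3CC[C@@H]2C)[C@]1(C)Cc1cc(OC)ccc1OC | intermediate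
34 | 2-{[(1R,2R,5S,8aS)-5-(2-Dec-ethyl)-1,2,5-trimethyl-1,2,3,5,6,7,8,8a-octahydronaphthalen-1-yl]methyl}benzene-1,4-diol | C[C@@H]1CC=C2[C@@H](CCC[C@@]2(C)CC[C@@]2(C)C3=CCCC(C)(C)[C@H]3CC[C@@H]2C)[C@]1(C)Cc1cc(O)ccc1O | intermediate
35 | bis(hydrogen sulfate) of 34 | C[C@@H]1CC=C2[C@@H](CCC[C@@]2(C)CC[C@@]2(C)C3=CCCC(C)(C)[C@H]3CC[C@@H]2C)[C@]1(C)Cc1cc(OS(=O)(=O)O)ccc1OS(=O)(=O)O | target

**Step count and risks**

Total step count: 24. Longest linear sequence: 20 steps (steps 2–14 and 18–24, from 3); steps 1 and 15–17 are side branches.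

Most likely to fail, step 19: the bridged transition state of the type 2 cycloaddition may be reached too slowly for this trisubstituted dienophile, so that thermal 1,5-hydrogen shift of the diene or oligomerization takes over. Fallback, setting out from 20 (and 26) and coming back at 30: ester 26 would be reduced with i-Bu2AlH to (2E)-2-[(2,5-dimethoxyphenyl)methyl]but-2-en-1-ol F1 and oxidized with MnO2 to (2E)-2-[(2,5-dimethoxyphenyl)methyl]but-2-enal F2. Diene ester 20 and F2 would then be joined in an intermolecular Diels–Alder reaction under a chiral oxazaborolidinium Lewis acid (catalyst control of the diene face, ortho and endo selectivity) to give the C4-ester C9-aldehyde adduct F3, and LiAlH4 reduction of F3 gives diol 30.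

Second, step 11: the catalyst may not differentiate the two flanks of the diazo carbon well enough on this large substrate (mixture of C4 epimers), or 1,2-hydride shift of the diazo ester to an enoate may compete with addition to the ketone. Fallback, setting out from 12 and coming back at 18: commercial ethyl 2-oxocyclohexane-1-carboxylate would be condensed with the appropriate enantiomer of valine tert-butyl ester to the chiral enamino ester ethyl 2-{[1-(tert-butoxy)-3-methyl-1-oxobutan-2-yl]amino}cyclohex-1-ene-1-carboxylate F4. Deprotonation with LiN(i-Pr)2 and alkylation with iodide 12 (chiral enamine alkylation, solvent and additive regime chosen for the (R) product) would give the α-quaternary imino ester F5, and mild aqueous acid hydrolysis gives 18.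

Third, step 6: the hindered ketone may resist reductive coupling, so that the aldehyde is simply reduced or the reaction stops at the diol stage. Fallback, setting out from 9 and coming back at 10: SmI2-mediated ketyl–aldehyde pinacol cyclization would give the cis-diol ethyl 2-[(1R,2S,4aR)-8,8a-dihydroxy-1,2,5,5-tetramethyldecahydronaphthalen-1-yl]acetate F6, thiocarbonyldiimidazole would convert it into the cyclic thiocarbonate F7, and Corey–Winter fragmentation with P(OMe)3 at reflux gives alkene 10.

**Further compounds**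

F1 | step 19 | (2E)-2-[(2,5-dimethoxyphenyl)methyl]but-2-en-1-ol | C/C=C(/CO)Cc1cc(OC)ccc1OC
F2 | step 19 | (2E)-2-[(2,5-dimethoxyphenyl)methyl]but-2-enal | C/C=C(/C=O)Cc1cc(OC)ccc1OC
F3 | step 19 | Diels–Alder adduct (4β-CO2Et, 9β-CHO analogue of 33) | C[C@@H]1CC=C2[C@@H](CCC[C@@]2(C(=O)OCC)CC[C@@]3(C)C4=CCCC(C)(C)[C@H]4CC[C@@H]3C)[C@]1(C=O)Cc1cc(OC)ccc1OC
F4 | step 11 | ethyl 2-{[1-(tert-butoxy)-3-methyl-1-oxobutan-2-yl]amino}cyclohex-1-ene-1-carboxylate (one enantiomer; configuration of the valine unit not encoded in the SMILES of F4 and F5) | CCOC(=O)C1=C(NC(C(C)C)C(=O)OC(C)(C)C)CCCC1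
F5 | step 11 | tert-butyl N-[(2R)-2-(2-Dec-ethyl)-2-(ethoxycarbonyl)cyclohexylidene]valinate | CCOC(=O)[C@@]1(CC[C@@]2(C)C3=CCCC(C)(C)[C@H]3CC[C@@H]2C)CCCCC1=NC(C(C)C)C(=O)OC(C)(C)C
F6 | step 6 | ethyl 2-[(1R,2S,4aR)-8,8a-dihydroxy-1,2,5,5-tetramethyldecahydronaphthalen-1-yl]acetate (cis-diol) | CCOC(=O)C[C@@]1(C)C2(O)C(O)CCC(C)(C)[C@H]2CC[C@@H]1C
F7 | step 6 | cyclic thiocarbonate of F6 | CCOC(=O)C[C@@]1(C)C23OC(=S)OC3CCC(C)(C)[C@H]2CC[C@@H]1C
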